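Ring A is cut across its two "para" bonds into two three-carbon halves, C10–C1–C2 (with C20) and C3–C4–C5 (with C19): the 1,3-relationship of the C19 and C20 carboxyls about C5 makes one half an acetoacetate dianion and the other a 2-(methoxycarbonyl)allyl bromide. Their [3+3] annulation (γ-alkylation, then 6-endo Michael addition) forms C2–C3 and C5–C10 in one flask. Removal of the C1 oxygen leaves a meso 1,3-diester whose enzymatic desymmetrisation sets the absolute configuration; C4 and C10 are then quaternised trans to the C5 side chain, ring B is closed by a Michael addition onto a ring C enone and ring D by a SmI2 ketyl–alkyne cyclisation.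

Key step: step 4

Remark: atom labels C1–C20 are gibberellane numbers (C19 on C4, C20 on C10, C7 on C6); β is the face of the hydrogens on C5 and C9, α the face of C19 and C20.
Assumption: pig liver esterase is taken to hydrolyse the ester on the carbon that becomes C10 (13 as drawn); the enantiotopic preference on this substrate cannot be predicted with certainty, and the fallback for step 7 gives either sense by choice of catalyst.

Step 1
Reactants: 1 3,3-diethoxypropan-1-ol
Product: 2 3,3-diethoxypropanal
Conditions: TEMPO (10 mol %), PhI(OAc)2, CH2Cl2, rt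
Reagents that add atoms: none
Why: TEMPO-catalysed oxidation of a primary alcohol should stop at the aldehyde and is mild enough to leave the diethyl acetal intact.

Step 2
Reactants: 2 3,3-diethoxypropanal; 3 methyl acrylate
Product: 4 racemic Morita–Baylis–Hillman alcohol
Conditions: DABCO (0.5 equiv), excess 3, neat, rt
Reagents that add atoms: none
Why: Morita–Baylis–Hillman reaction of an unhindered aliphatic aldehyde with an acrylate; the carbinol centre is racemic and is erased in step 3.

Step 3
Reactants: 4 Morita–Baylis–Hillman alcohol
Product: 6 methyl (2Z)-2-(bromomethyl)-5,5-diethoxypent-2-enoate, via allylic mesylate 5 (not isolated)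
Conditions: MsCl, Et3N, CH2Cl2, 0 °C; then LiBr, acetone, rt
Reagents that add atoms: lithium bromide [Li+].[Br-]; methanesulfonyl chloride CS(=O)(=O)Cl (its atoms stay only in 5)
Why: SN2′ displacement of the secondary allylic mesylate by bromide should give the conjugated, thermodynamically preferred (Z)-2-(bromomethyl)alk-2-enoate under non-acidic conditions that spare the acetal.

Step 4
Reactants: 7 methyl acetoacetate; 6 methyl (2Z)-2-(bromomethyl)-5,5-diethoxypent-2-enoate
Product: 9 racemic dimethyl 2-(2,2-diethoxyethyl)-4-oxocyclohexane-1,3-dicarboxylate, via acyclic keto diester 8 (not isolated)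
Conditions: NaH, then n-BuLi, THF, 0 °C; 6, −78 → 0 °C; then NaOMe (cat.), MeOH, rt; aq. NH4Cl
Reagents that add atoms: none
Why: The 1,3-dianion of 7 alkylates through its terminal (γ) carbon, the future C2, at the primary allylic carbon of 6, the future C3, by SN2 to give the enolate of 8 with the alkylidene ester intact; under catalytic methoxide the β-keto ester carbon, the future C10, then adds 1,4 to the β-carbon of that trisubstituted acrylate, the future C5, and the new ester enolate is quenched by the more acidic β-keto ester proton, so the closure is driven to the cyclic β-keto ester enolate. The closest known reaction type is γ-alkylation of an acetoacetate dianion followed by intramolecular Michael addition, i.e. the [3+3] annulation of 1,3-dicarbonyl bis-nucleophiles with 2-(halomethyl)acrylates. Ring A closes in the 6-endo-trig mode. C5 is formed as a racemate and C4 and C10 remain epimerisable, so no stereocontrol is asked of this step; the centres are corrected when the product is converted into the meso diester 12. The selectivities needed are γ- over α-alkylation (the terminal carbanion of the dianion is the more reactive), SN2 over SN2′ attack (primary bromide against a β-substituted alkene terminus) and C- over O-cyclisation (a six-membered carbocycle against an eight-membered enol ether).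

Step 5
Reactants: 9 cyclic β-keto diester
Product: 10 racemic enol triflate
Conditions: NaH, PhNTf2, THF, 0 °C → rt
Reagents that add atoms: N-phenylbis(trifluoromethanesulfonimide) O=S(=O)(N(c1ccccc1)S(=O)(=O)C(F)(F)F)C(F)(F)F
Why: O-sulfonylation of the sodium enolate of the cyclic β-keto ester should give the ester-conjugated enol triflate (C1=C10) regiospecifically.

Step 6
Reactants: 10 enol triflate
Product: 12 meso dimethyl (1R,2r,3S)-2-(2,2-diethoxyethyl)cyclohexane-1,3-dicarboxylate, via diester epimer mixture 11 (not isolated)
Conditions: H2 (3 atm), PtO2, NaHCO3, MeOH, rt; filter; then NaOMe, MeOH, 50 °C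
Reagents that add atoms: none
Why: catalytic hydrogenolysis–hydrogenation of the enol triflate removes the C1 oxygen, and methoxide equilibration of the two ester-bearing centres should funnel the mixture to the all-equatorial isomer, which is meso.

Step 7
Reactants: 12 meso diester
Product: 13 (1R,2S,3S)-2-(2,2-diethoxyethyl)-3-(methoxycarbonyl)cyclohexane-1-carboxylic acid
Conditions: pig liver esterase, 0.1 M phosphate buffer (pH 7.5), rt; extraction at pH 4
Reagents that add atoms: water O
Why: enzymatic desymmetrisation of a meso diester, in which the esterase distinguishes the enantiotopic ester groups and thereby fixes C5 and decides which carbon becomes C4 and which C10.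

Step 8
Reactants: 13 half-ester
Product: 14 (1R,2S,3R)-2-(2,2-diethoxyethyl)-3-(methoxycarbonyl)-3-methylcyclohexane-1-carboxylic acid
Conditions: LDA (2.2 equiv), THF–DMPU, −78 °C; MeI, −78 → −20 °C; cold dilute HCl
Reagents that add atoms: iodomethane CI
Why: ester enolate alkylation in the presence of a carboxylate, which is not enolised at −78 °C, so only C4 reacts; methyl iodide should enter on the equatorial face, trans to the C5 side chain, to give the 4β-methyl, 4α-ester arrangement.

Step 9
Reactants: 14 methylated acid
Product: 15 dimethyl (1R,2S,3R)-2-(2,2-diethoxyethyl)-1-methylcyclohexane-1,3-dicarboxylate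
Conditions: TMSCHN2, MeOH–toluene, 0 °C
Reagents that add atoms: (trimethylsilyl)diazomethane C[Si](C)(C)C=[N+]=[N-]
Why: non-acidic esterification of a hindered acid that does not touch the acetal.

Step 10
Reactants: 15 diester
Product: 16 tertiary α-bromo ester (C10 epimers)
Conditions: LDA (1.05 equiv), THF, −78 °C; inverse addition to CBr4, −78 °C; aq. NH4Cl
Reagents that add atoms: tetrabromomethane BrC(Br)(Br)Br
Why: electrophilic bromination of the only enolisable ester (C10–H); the configuration of the bromide is irrelevant because it becomes a radical.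

Step 11
Reactants: 17 3-ethoxycyclohex-2-en-1-one
Product: 18 1-ethoxy-3-(trimethylsilyloxy)cyclohexa-1,3-diene
Conditions: LDA, THF, −78 °C; TMSCl
Reagents that add atoms: chlorotrimethylsilane C[Si](C)(C)Cl
Why: kinetic α′-deprotonation of the vinylogous ester and O-silylation (silyl enol ether formation) give the 2-silyloxy diene whose free terminus is the future C9.

Step 12
Reactants: 16 tertiary α-bromo ester; 18 silyloxy diene
Product: 19 C10-quaternised ring A diester carrying the 4-ethoxy-2-oxocyclohex-3-enyl ring (C9 epimers)
Conditions: fac-Ir(ppy)3 (1 mol %), 2,6-lutidine, MeCN, blue LEDs, rt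
Reagents that add atoms: none
Why: photoredox radical α-alkylation of a silyl enol ether, in which the tertiary α-ester radical at C10 adds to the unsubstituted diene terminus and oxidation with loss of the silyl group restores the vinylogous ester; the C10–C9 bond should form on the equatorial β-face, away from the axial C19 ester and trans to the C5 side chain, and the C9 mixture is tolerated because C9 stays epimerisable.

Step 13
Reactants: 19 vinylogous ester
Product: 21 β-propargyl enone aldehyde (C9 epimers), via tertiary propargyl carbinol 20 (not isolated)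
Conditions: HC≡CCH2MgBr (freshly prepared), THF, −78 °C; then 1 M HCl, THF, rt
Reagents that add atoms: propargylmagnesium bromide C#CC[Mg]Br; water O
Why: Stork–Danheiser sequence, i.e. 1,2-addition to the vinylogous ester carbonyl (C8) followed by acid-mediated transposition to the C13 enone, with the two neopentyl-type esters too hindered to react and the same acid unmasking the C7 aldehyde.

Step 14
Reactants: 21 β-propargyl enone aldehyde
Product: 22 tricyclic keto aldehyde (rings A B C)
Conditions: pyrrolidine (20 mol %), AcOH (20 mol %), CH2Cl2, rt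
Reagents that add atoms: none
Why: intramolecular enamine Michael addition (5-exo-trig) of C6 to the enone β-carbon C8 closes ring B and makes C8 quaternary; C9 equilibrates through the dienamine, the cis B/C closure should go through the epimer with C11 pseudo-equatorial on ring B (9β-H, propargyl β), and the epimerisable C6 should settle with the formyl group β and trans to C4.

Step 15
Reactants: 22 tricyclic keto aldehyde
Product: 24 tricyclic keto triester, via carboxylic acid 23 (not isolated)
Conditions: NaClO2, NaH2PO4, 2-methyl-2-butene, t-BuOH–H2O, 0 °C; then TMSCHN2, MeOH–toluene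
Reagents that add atoms: sodium chlorite [Na+].[O-]Cl=O; (trimethylsilyl)diazomethane C[Si](C)(C)C=[N+]=[N-]
Why: Pinnick oxidation converts the aldehyde into the C7 acid without touching ketone or alkyne, and diazoalkane esterification protects it for the samarium step.

Step 16
Reactants: 24 tricyclic keto triester
Product: 25 trimethyl ester of the target gibberellin
Conditions: SmI2 (3 equiv), HMPA, t-BuOH, THF, 0 °C
Reagents that add atoms: none
Why: SmI2 ketyl–alkyne reductive cyclisation (5-exo-dig) joins C13 to C16 and should deliver the bridgehead 13-hydroxyl and the exocyclic C16=C17 methylene at once; the C13 configuration is dictated by the bridge from C8.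

Step 17
Reactants: 25 trimethyl ester of the target gibberellin
Product: 26 target gibberellin triacid (ent-13-hydroxygibberell-16-ene-7,19,20-trioic acid)
Conditions: n-PrSLi, HMPA, rt; then aq. HCl
Reagents that add atoms: none
Why: SN2 demethylation of methyl esters by thiolate cleaves even the hindered C19 and C20 esters without epimerising C6 or disturbing the tertiary alcohol and the alkene.

Compound list
1 | 3,3-diethoxypropan-1-ol | OCCC(OCC)OCC | starting material
2 | 3,3-diethoxypropanal | O=CCC(OCC)OCC | intermediate
3 | methyl acrylate | C=CC(=O)OC | starting material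
4 | methyl 5,5-diethoxy-3-hydroxy-2-methylidenepentanoate (racemic) | C=C(C(=O)OC)C(O)CC(OCC)OCC | intermediate
5 | methyl 5,5-diethoxy-3-(methanesulfonyloxy)-2-methylidenepentanoate (racemic) | C=C(C(=O)OC)C(OS(C)(=O)=O)CC(OCC)OCC | intermediate
6 | methyl (2Z)-2-(bromomethyl)-5,5-diethoxypent-2-enoate | BrC/C(=C\CC(OCC)OCC)C(=O)OC | intermediate
7 | methyl acetoacetate | CC(=O)CC(=O)OC | starting material
8 | dimethyl (2E)-2-(3,3-diethoxypropylidene)-5-oxoheptanedioate (formed as its enolate) | COC(=O)CC(=O)CC/C(=C\CC(OCC)OCC)C(=O)OC | intermediate
9 | dimethyl 2-(2,2-diethoxyethyl)-4-oxocyclohexane-1,3-dicarboxylate (racemic; all-trans isomer drawn; ester centres epimerisable, largely enolised) | COC(=O)[C@@H]1C(=O)CC[C@H](C(=O)OC)[C@H]1CC(OCC)OCC | intermediate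
10 | dimethyl 2-(2,2-diethoxyethyl)-4-(trifluoromethanesulfonyloxy)cyclohex-3-ene-1,3-dicarboxylate (racemic; 1,2-trans drawn) | COC(=O)C1=C(OS(=O)(=O)C(F)(F)F)CC[C@H](C(=O)OC)[C@H]1CC(OCC)OCC | intermediate
11 | dimethyl 2-(2,2-diethoxyethyl)cyclohexane-1,3-dicarboxylate (mixture of C1/C3 epimers) | COC(=O)C1CCCC(C(=O)OC)C1CC(OCC)OCC | intermediate
12 | dimethyl (1R,2r,3S)-2-(2,2-diethoxyethyl)cyclohexane-1,3-dicarboxylate (meso; esters cis to each other, side chain trans to both) | COC(=O)[C@@H]1CCC[C@H](C(=O)OC)[C@H]1CC(OCC)OCC | intermediate
13 | (1R,2S,3S)-2-(2,2-diethoxyethyl)-3-(methoxycarbonyl)cyclohexane-1-carboxylic acid (acid on future C10) | OC(=O)[C@@H]1CCC[C@H](C(=O)OC)[C@H]1CC(OCC)OCC | intermediate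
14 | (1R,2S,3R)-2-(2,2-diethoxyethyl)-3-(methoxycarbonyl)-3-methylcyclohexane-1-carboxylic acid (4β-methyl, 4α-ester) | OC(=O)[C@@H]1CCC[C@@](C)(C(=O)OC)[C@H]1CC(OCC)OCC | intermediate
15 | dimethyl (1R,2S,3R)-2-(2,2-diethoxyethyl)-1-methylcyclohexane-1,3-dicarboxylate | COC(=O)[C@@H]1CCC[C@@](C)(C(=O)OC)[C@H]1CC(OCC)OCC | intermediate
16 | dimethyl (1R,2R)-3-bromo-2-(2,2-diethoxyethyl)-1-methylcyclohexane-1,3-dicarboxylate (both C3 epimers) | COC(=O)C1(Br)CCC[C@@](C)(C(=O)OC)[C@H]1CC(OCC)OCC | intermediate
17 | 3-ethoxycyclohex-2-en-1-one | CCOC1=CC(=O)CCC1 | starting material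
18 | 1-ethoxy-3-(trimethylsilyloxy)cyclohexa-1,3-diene | CCOC1=CC(O[Si](C)(C)C)=CCC1 | intermediate
19 | dimethyl 2-(2,2-diethoxyethyl)-3-(4-ethoxy-2-oxocyclohex-3-en-1-yl)-1-methylcyclohexane-1,3-dicarboxylate (4β-Me, 4α- and 10α-CO2Me, 5β-H, C9 on the β-face of C10; C9 epimers) | CCOC2=CC(=O)C(CC2)[C@]1(C(=O)OC)CCC[C@@](C)(C(=O)OC)[C@H]1CC(OCC)OCC | intermediate
20 | dimethyl 2-(2,2-diethoxyethyl)-3-[4-ethoxy-2-hydroxy-2-(prop-2-yn-1-yl)cyclohex-3-en-1-yl]-1-methylcyclohexane-1,3-dicarboxylate (ring A as in 19; C8 and C9 epimers) | CCOC2=CC(O)(CC#C)C(CC2)[C@]1(C(=O)OC)CCC[C@@](C)(C(=O)OC)[C@H]1CC(OCC)OCC | intermediate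
21 | dimethyl 1-methyl-3-[4-oxo-2-(prop-2-yn-1-yl)cyclohex-2-en-1-yl]-2-(2-oxoethyl)cyclohexane-1,3-dicarboxylate (ring A as in 19; C9 epimers) | C#CCC1=CC(=O)CCC1[C@]2(C(=O)OC)CCC[C@@](C)(C(=O)OC)[C@H]2CC=O | intermediate
22 | tricyclic keto aldehyde: rings A, B and C of the target with C13 ketone, 8β-propargyl, 6β-formyl, 9β-H, 4β-methyl and 4α,10α-bis(methoxycarbonyl) | C#CC[C@]23CC(=O)CC[C@H]2[C@]1(C(=O)OC)CCC[C@@](C)(C(=O)OC)[C@H]1[C@@H]3C=O | intermediate
23 | the C7 carboxylic acid corresponding to 22 | C#CC[C@]23CC(=O)CC[C@H]2[C@]1(C(=O)OC)CCC[C@@](C)(C(=O)OC)[C@H]1[C@@H]3C(=O)O | intermediate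
24 | the C7, C19, C20 trimethyl ester corresponding to 22 (ring D seco form of the target trimethyl ester, with C13 ketone and 8β-propargyl) | C#CC[C@]23CC(=O)CC[C@H]2[C@]1(C(=O)OC)CCC[C@@](C)(C(=O)OC)[C@H]1[C@@H]3C(=O)OC | intermediate
25 | trimethyl ester of the target gibberellin (trimethyl ent-13-hydroxygibberell-16-ene-7,19,20-trioate) | C=C1C[C@]23C[C@@]1(O)CC[C@H]2[C@]1(C(=O)OC)CCC[C@@](C)(C(=O)OC)[C@H]1[C@@H]3C(=O)OC | intermediate
26 | target gibberellin triacid (ent-13-hydroxygibberell-16-ene-7,19,20-trioic acid) | C=C1C[C@]23C[C@@]1(O)CC[C@H]2[C@]1(C(=O)O)CCC[C@@](C)(C(=O)O)[C@H]1[C@@H]3C(=O)O | target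

Total steps: 17. Longest linear sequence: 16 (steps 1–10 and 12–17; step 11 makes the side fragment 18).

Steps most likely to fail

Step 12 (C9–C10 bond). Reduction or loss of HBr from the tertiary bromide may outrun radical addition at the crowded C10, or the diene may add on the α-face. The fallback is an oxidative enolate heterocoupling that sets out from 15 and 17 and returns at 19: the lithium enolate of 15 (LDA, THF, −78 °C) and the kinetic lithium enolate of 17 are combined and oxidised with Fe(acac)3 (2 equiv), which should join C10 to C9 directly. It makes no new compound.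

Step 14 (ring B, C8 and C9). The hindered aldehyde enamine may fail to attack the β,β-disubstituted enone, the aldehyde may instead condense with the ring C ketone, or closure may go through the wrong C9 epimer. The fallback changes the donor and sets out from 21: Pinnick oxidation gives the carboxylic acid F1, and TMSCHN2 gives the methyl ester F2. A thermodynamic base (Cs2CO3, MeCN, or catalytic t-BuOK in t-BuOH–THF) should then close ring B by intramolecular Michael addition of the ester enolate, with C9 equilibrating through the dienolate. This returns to the route at 24 and skips step 15.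

Step 7 (desymmetrisation). The esterase may show low enantiotopic-group selectivity or hydrolyse the other ester. The fallback sets out from 12: saponification (LiOH, THF–H2O) gives the meso diacid F3, and dehydration (Ac2O, 60 °C) gives the bicyclic meso anhydride F4. Alkaloid-mediated methanolysis (MeOH, toluene, −20 °C, with a quinidine- or quinine-derived catalyst such as (DHQD)2AQN or its pseudo-enantiomer, chosen for the required sense) should then open the anhydride enantioselectively to the half-ester. This returns to the route at 13.

Further compounds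
F0 | step 12 | none | none
F1 | step 14 | [2-(prop-2-yn-1-yl)-4-oxocyclohex-2-en-1-yl] ring A diester with a C6 carboxymethyl group (acid from 21) | C#CCC1=CC(=O)CCC1[C@]2(C(=O)OC)CCC[C@@](C)(C(=O)OC)[C@H]2CC(=O)O
F2 | step 14 | methyl ester of F1 | C#CCC1=CC(=O)CCC1[C@]2(C(=O)OC)CCC[C@@](C)(C(=O)OC)[C@H]2CC(=O)OC
F3 | step 7 | (1R,2r,3S)-2-(2,2-diethoxyethyl)cyclohexane-1,3-dicarboxylic acid (meso) | OC(=O)[C@@H]1CCC[C@H](C(=O)O)[C@H]1CC(OCC)OCC
F4 | step 7 | 9-(2,2-diethoxyethyl)-3-oxabicyclo[3.3.1]nonane-2,4-dione (meso; side chain anti to the anhydride bridge) | O=C2[C@@H]1CCC[C@H](C(=O)O2)[C@H]1CC(OCC)OCC
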